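## Retrosynthetic overview

1. 19 ⇒ 17: open the only ring at the alkyl C6–O bond and remove C3–OAc together. One oxidative 1,4-acetoxylactonisation of a 2-methyl-1,3-diene (last step) creates both C–O bonds, the E C4=C5 alkene and the C6 stereocentre.
2. 17 ⇒ 15: one fluoride step unmasks CO2H and C2–OH. The C8–O acyl bond comes from methacrylic anhydride.
3. 15 ⇒ 13 + 4: the C7–C8 bond comes from a catalytic asymmetric syn allylboration, which sets 7R and 8R.
4. 13 ⇒ 7 + 10 (Morita–Baylis–Hillman, carbonate, copper borylation); 10 ⇒ 8 + 9; 7 ⇒ 5 + 6; 4 ⇒ 1, which carries the E C10=C1 alkene.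
5. Ring order: there is one ring only, the γ-lactone, closed in step 11.

**Locants used.** The lactone is C12(=O)–C11(=C13H2)–C7H–C6H–O. C6 carries C5H=C4(C15H3)–C3H2OAc. C7 carries C8H(O-methacryloyl)–C9H2–C10(C14H3)=C1H–C2H2OH. The target is 6R,7R,8R with a trans lactone and both trisubstituted alkenes E.

**Assumption.** Compound 1 is bought as the pure E isomer.

## Route

**Step 1**
Reactants: 1 (E)-3-methylpent-2-en-4-yn-1-ol
Product: 2 tert-butyl(dimethyl){[(2E)-3-methylpent-2-en-4-yn-1-yl]oxy}silane
Conditions: TBSCl (1.1 equiv), imidazole (1.5 equiv), CH2Cl2, 0 °C to rt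
Reagents that add atoms: tert-butyldimethylsilyl chloride (TBSCl), CC(C)(C)[Si](C)(C)Cl
Why: Routine imidazole-promoted silyl ether protection of the only hydroxyl, so that later only C8–OH can be acylated; no stereocentre is involved and the E alkene is untouched.

**Step 2**
Reactants: 2 tert-butyl(dimethyl){[(2E)-3-methylpent-2-en-4-yn-1-yl]oxy}silane
Product: 4 (3E)-5-(tert-butyldimethylsilyloxy)-3-methylpent-3-enal, via dienylboronate 3 (not isolated)
Conditions: HBpin (1.1 equiv), Cp2Zr(H)Cl (5 mol %), Et3N (10 mol %), neat, 50 °C; then THF, NaH2PO4/Na2HPO4 buffer (pH 7), 30 % H2O2, 0 °C; used crude at once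
Reagents that add atoms: hydrogen peroxide, OO (aldehyde oxygen); pinacolborane, CC1(C)OBOC1(C)C (Bpin of 3 only)
Why: Hydroboration–oxidation: the zirconium-catalysed syn, anti-Markovnikov hydroboration picks the terminal alkyne over the trisubstituted alkene, and buffered boronate oxidation releases a dienol that is protonated kinetically at C9, so the β,γ-unsaturated aldehyde keeps the E C10=C1 bond.

**Step 3**
Reactants: 5 acryloyl chloride; 6 2-(trimethylsilyl)ethanol
Product: 7 2-(trimethylsilyl)ethyl acrylate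
Conditions: Et3N (1.2 equiv), BHT (trace), CH2Cl2, 0 °C
Reagents that add atoms: none
Why: Simple acyl chloride esterification; this ester is chosen because fluoride later removes it in the same operation as the TBS group.

**Step 4**
Reactants: 8 methacrolein; 9 (triphenylphosphoranylidene)acetaldehyde
Product: 10 (2E)-4-methylpenta-2,4-dienal
Conditions: 8 (3 equiv), toluene, sealed flask, 80 °C, 16 h
Reagents that add atoms: none
Why: Wittig olefination by a stabilised ylide gives the E enal, and the excess of volatile 8 suppresses a second homologation.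

**Step 5**
Reactants: 7 2-(trimethylsilyl)ethyl acrylate; 10 (2E)-4-methylpenta-2,4-dienal
Product: 11 rac-2-(trimethylsilyl)ethyl (4E)-3-hydroxy-6-methyl-2-methylidenehepta-4,6-dienoate
Conditions: quinuclidine (0.25 equiv), MeOH (0.75 equiv), neat, rt, 48–72 h
Reagents that add atoms: none
Why: Morita–Baylis–Hillman reaction: the amine adds to the unsubstituted acrylate rather than to the β-substituted dienal and the enolate adds 1,2 to 10; the carbinol centre is racemic on purpose because step 7 erases it.

**Step 6**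
Reactants: 11 rac-2-(trimethylsilyl)ethyl (4E)-3-hydroxy-6-methyl-2-methylidenehepta-4,6-dienoate
Product: 12 rac-2-(trimethylsilyl)ethyl (4E)-3-[(tert-butoxycarbonyl)oxy]-6-methyl-2-methylidenehepta-4,6-dienoate
Conditions: Boc2O (1.2 equiv), DMAP (5 mol %), CH2Cl2, 0 °C
Reagents that add atoms: di-tert-butyl dicarbonate (Boc2O), CC(C)(C)OC(=O)OC(=O)OC(C)(C)C
Why: DMAP-catalysed carbonate formation turns the hydroxyl into a leaving group that regenerates an alkoxide for copper turnover in step 7.

**Step 7**
Reactants: 12 rac-2-(trimethylsilyl)ethyl (4E)-3-[(tert-butoxycarbonyl)oxy]-6-methyl-2-methylidenehepta-4,6-dienoate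
Product: 13 2-(trimethylsilyl)ethyl (2E,4E)-6-methyl-2-[(4,4,5,5-tetramethyl-1,3,2-dioxaborolan-2-yl)methyl]hepta-2,4,6-trienoate (dienyl group cis to CH2B)
Conditions: B2pin2 (1.1 equiv), CuCl (5 mol %), Xantphos (5 mol %), KOt-Bu (10 mol %), THF, 0 °C to rt
Reagents that add atoms: bis(pinacolato)diboron, CC1(C)OB(OC1(C)C)B1OC(C)(C)C(C)(C)O1
Why: Copper-catalysed γ-selective (SN2') allylic borylation: the monovalent copper boryl adds to the acrylate CH2 (C13) and the carbonate is expelled, and as usual for ester-derived Baylis–Hillman substrates the C7 substituent ends trans to the ester, that is cis to CH2B.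

**Step 8**
Reactants: 13 2-(trimethylsilyl)ethyl (2E,4E)-6-methyl-2-[(pinacolboryl)methyl]hepta-2,4,6-trienoate; 4 (3E)-5-(tert-butyldimethylsilyloxy)-3-methylpent-3-enal
Product: 15 2-(trimethylsilyl)ethyl (3R,4E)-3-[(1R,3E)-5-(tert-butyldimethylsilyloxy)-1-hydroxy-3-methylpent-3-en-1-yl]-6-methyl-2-methylidenehepta-4,6-dienoate (syn; 7R,8R), via boric ester adduct 14 (not isolated)
Conditions: (S)-TRIP [(S)-3,3'-bis(2,4,6-triisopropylphenyl)-1,1'-binaphthyl-2,2'-diyl hydrogen phosphate] (10 mol %), 4 Å MS, toluene, −20 to 0 °C, 48 h; aq. NaHCO3 work-up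
Reagents that add atoms: none
Why: Chiral phosphoric acid-catalysed allylboration through a closed chair transition state: the acid binds a boronate oxygen and the formyl hydrogen, (S)-TRIP (mirror image of the acid that sends allyl-Bpin to the Re face) opens the Si face of 4 to give 8R, and the dienyl group cis to CH2B sits axial so the syn 7R,8R adduct forms.

**Step 9**
Reactants: 15 2-(trimethylsilyl)ethyl (3R,4E)-3-[(1R,3E)-5-(tert-butyldimethylsilyloxy)-1-hydroxy-3-methylpent-3-en-1-yl]-6-methyl-2-methylidenehepta-4,6-dienoate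
Product: 16 2-(trimethylsilyl)ethyl (3R,4E)-3-[(1R,3E)-5-(tert-butyldimethylsilyloxy)-3-methyl-1-(methacryloyloxy)pent-3-en-1-yl]-6-methyl-2-methylidenehepta-4,6-dienoate
Conditions: methacrylic anhydride (1.5 equiv), Et3N (2 equiv), DMAP (0.2 equiv), BHT (trace), CH2Cl2, 0 °C to rt
Reagents that add atoms: methacrylic anhydride, C=C(C)C(=O)OC(=O)C(C)=C
Why: DMAP-catalysed (Steglich-type) acylation forms the acyl C–O bond without touching the C8–O bond, so 8R is retained, and it outruns lactonisation onto the bulky ester.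

**Step 10**
Reactants: 16 2-(trimethylsilyl)ethyl (3R,4E)-3-[(1R,3E)-5-(tert-butyldimethylsilyloxy)-3-methyl-1-(methacryloyloxy)pent-3-en-1-yl]-6-methyl-2-methylidenehepta-4,6-dienoate
Product: 17 (3R,4E)-3-[(1R,3E)-5-hydroxy-3-methyl-1-(methacryloyloxy)pent-3-en-1-yl]-6-methyl-2-methylidenehepta-4,6-dienoic acid
Conditions: TBAF (4 equiv), AcOH (4 equiv), THF, 0 °C to rt; NaH2PO4 work-up (pH 4); used without storage
Reagents that add atoms: none
Why: Fluoride-triggered β-silyl fragmentation of the ester (ethene loss) and Si–O cleavage of the TBS ether occur in one buffered deprotection that leaves the methacrylate, the skipped triene and both stereocentres alone.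

**Step 11**
Reactants: 17 (3R,4E)-3-[(1R,3E)-5-hydroxy-3-methyl-1-(methacryloyloxy)pent-3-en-1-yl]-6-methyl-2-methylidenehepta-4,6-dienoic acid
Product: 19 (1R,3E)-1-{(2R,3R)-2-[(1E)-3-acetoxy-2-methylprop-1-en-1-yl]-4-methylidene-5-oxooxolan-3-yl}-5-hydroxy-3-methylpent-3-en-1-yl 2-methylprop-2-enoate (target), via allylpalladium acetate 18 (not isolated)
Conditions: Pd(OAc)2 (5 mol %), hydroquinone (10 mol %), Co(salophen) (C20H14CoN2O2, 5 mol %), LiOAc (2 equiv), O2 (1 atm), acetone/AcOH 4:1 (0.02 M), rt, 24 h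
Reagents that add atoms: acetic acid, CC(=O)O (the C3 acetate); palladium diacetate, CC(=O)O[Pd]OC(C)=O (metal of 18 only)
Why: Proposed new method: substrate-controlled aerobic 1,4-acetoxylactonisation of an acyclic 4-substituted 2-methyl-1,3-diene by a tethered 2-methylene carboxylic acid; divalent palladium binds the conjugated diene in preference to the isolated and electron-poor alkenes, the carboxylate adds 5-exo to C6 anti to the metal to give the syn-η3-allyl complex 18 over C5–C4–C3, and quinone-activated 18 is opened by acetate at the unhindered CH2 terminus C3, which gives C3–OAc and, because C6 lies syn to the C4 methyl in 18, the E C4=C5 alkene; C3 is not stereogenic, so the cis or trans course of the second attack does not matter; C6 is set from C7 because oxypalladation is reversible in AcOH (β-acyloxy elimination) while acetate attack is slow, so the less strained complex, which holds the C8 branch and the allyl-metal unit on opposite faces of the new ring, is drained to the trans 6R lactone; zerovalent palladium is reoxidised through benzoquinone, Co(salophen) and O2, water is the only coproduct, and the low quinone level avoids Diels–Alder loss of the diene and spares the free allylic alcohol; the closest known reaction type is the quinone-mediated palladium-catalysed intramolecular 1,4-oxyacyloxylation of conjugated dienes (cycloalkadienylacetic acids, acyclic dienols), which has not been shown for an acyclic dienoic acid, for an acrylic acid nucleophile or for 1,2-induction from an allylic stereocentre.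

## Compound list

1 | (E)-3-methylpent-2-en-4-yn-1-ol | C#C/C(C)=C/CO | starting material
2 | tert-butyl(dimethyl){[(2E)-3-methylpent-2-en-4-yn-1-yl]oxy}silane | C#C/C(C)=C/CO[Si](C)(C)C(C)(C)C | intermediate
3 | 2-[(1E,3E)-5-(tert-butyldimethylsilyloxy)-3-methylpenta-1,3-dien-1-yl]-4,4,5,5-tetramethyl-1,3,2-dioxaborolane | CC1(C)OB(/C=C/C(C)=C/CO[Si](C)(C)C(C)(C)C)OC1(C)C | intermediate
4 | (3E)-5-(tert-butyldimethylsilyloxy)-3-methylpent-3-enal | O=CC/C(C)=C/CO[Si](C)(C)C(C)(C)C | intermediate
5 | acryloyl chloride | C=CC(=O)Cl | starting material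
6 | 2-(trimethylsilyl)ethanol | C[Si](C)(C)CCO | starting material
7 | 2-(trimethylsilyl)ethyl acrylate | C=CC(=O)OCC[Si](C)(C)C | intermediate
8 | methacrolein | C=C(C)C=O | starting material
9 | (triphenylphosphoranylidene)acetaldehyde | O=CC=P(c1ccccc1)(c1ccccc1)c1ccccc1 | starting material
10 | (2E)-4-methylpenta-2,4-dienal | C=C(C)/C=C/C=O | intermediate
11 | rac-2-(trimethylsilyl)ethyl (4E)-3-hydroxy-6-methyl-2-methylidenehepta-4,6-dienoate | C=C(C)/C=C/C(O)C(=C)C(=O)OCC[Si](C)(C)C | intermediate
12 | rac-2-(trimethylsilyl)ethyl (4E)-3-[(tert-butoxycarbonyl)oxy]-6-methyl-2-methylidenehepta-4,6-dienoate | C=C(C)/C=C/C(OC(=O)OC(C)(C)C)C(=C)C(=O)OCC[Si](C)(C)C | intermediate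
13 | 2-(trimethylsilyl)ethyl (2E,4E)-6-methyl-2-[(4,4,5,5-tetramethyl-1,3,2-dioxaborolan-2-yl)methyl]hepta-2,4,6-trienoate | C=C(C)/C=C/C=C(\CB1OC(C)(C)C(C)(C)O1)C(=O)OCC[Si](C)(C)C | intermediate
14 | O-(pinacolboryl) boric ester of 15 (7R,8R) | CC1(C)OB(O[C@H](C/C(C)=C/CO[Si](C)(C)C(C)(C)C)[C@H](/C=C/C(C)=C)C(=C)C(=O)OCC[Si](C)(C)C)OC1(C)C | intermediate
15 | 2-(trimethylsilyl)ethyl (3R,4E)-3-[(1R,3E)-5-(tert-butyldimethylsilyloxy)-1-hydroxy-3-methylpent-3-en-1-yl]-6-methyl-2-methylidenehepta-4,6-dienoate | O[C@H](C/C(C)=C/CO[Si](C)(C)C(C)(C)C)[C@H](/C=C/C(C)=C)C(=C)C(=O)OCC[Si](C)(C)C | intermediate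
16 | 2-(trimethylsilyl)ethyl (3R,4E)-3-[(1R,3E)-5-(tert-butyldimethylsilyloxy)-3-methyl-1-(methacryloyloxy)pent-3-en-1-yl]-6-methyl-2-methylidenehepta-4,6-dienoate | C=C(C)C(=O)O[C@H](C/C(C)=C/CO[Si](C)(C)C(C)(C)C)[C@H](/C=C/C(C)=C)C(=C)C(=O)OCC[Si](C)(C)C | intermediate
17 | (3R,4E)-3-[(1R,3E)-5-hydroxy-3-methyl-1-(methacryloyloxy)pent-3-en-1-yl]-6-methyl-2-methylidenehepta-4,6-dienoic acid | C=C(C)C(=O)O[C@H](C/C(C)=C/CO)[C@H](/C=C/C(C)=C)C(=C)C(=O)O | intermediate
18 | trans-lactone allylpalladium acetate (η3 over C5–C4–C3, drawn in its η1 C3–Pd form) | C=C(C)C(=O)O[C@H](C/C(C)=C/CO)[C@H]1C(=C)C(=O)O[C@@H]1/C=C(\C)C[Pd]OC(C)=O | intermediate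
19 | (1R,3E)-1-{(2R,3R)-2-[(1E)-3-acetoxy-2-methylprop-1-en-1-yl]-4-methylidene-5-oxooxolan-3-yl}-5-hydroxy-3-methylpent-3-en-1-yl 2-methylprop-2-enoate (CNP0323189.1) | C=C(C)C(=O)O[C@H](C/C(C)=C/CO)[C@H]1C(=C)C(=O)O[C@@H]1/C=C(\C)COC(C)=O | target

## Step count and risks

Total steps: 11. Longest linear sequence: 8 (step 4 or 3, then 5, 6, 7, 8, 9, 10, 11).

**Step 11 (the new step).**
- Risks: an insufficient trans/cis ratio at C6, competing intermolecular 1,4-diacetoxylation, Diels–Alder loss of the diene to quinone, and partial Z alkene from an anti allyl complex.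
- The fallback uses known chemistry only, sets out from 17 and comes back at 19.
- Iodolactonisation of 17 (I2, NaHCO3, MeCN, 0 °C) closes the same C6–O bond 5-exo. The first-formed secondary allylic iodide equilibrates to the primary isomer, the (E)-iodomethyl trans-lactone F1, which is separated from any cis isomer.
- SN2 displacement by KOAc in DMF at rt then gives 19.

**Step 8.**
- Risks: the ester-deactivated boronate may be too slow for a phosphoric acid at low temperature, aldehyde 4 may slip into conjugation while it waits, and aliphatic aldehydes give lower ee.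

**Step 5.**
- Risks: Baylis–Hillman reactions of enals are slow, and the dienal can oligomerise or act as the Michael acceptor itself.
- The fallback sets out from 6 and 10 and comes back at 11.
- Propiolic acid is esterified by 6 (DCC, DMAP, CH2Cl2) to 2-(trimethylsilyl)ethyl propiolate F2.
- i-Bu2AlH with N-methylmorpholine N-oxide (THF, 0 °C) hydroaluminates it to the α-(diisobutylalumino)acrylate F3. This adds 1,2 to 10 within hours and gives 11 after aqueous work-up.

## Further compounds

F1 | step 11 | (1R,3E)-5-hydroxy-1-{(2R,3R)-2-[(1E)-3-iodo-2-methylprop-1-en-1-yl]-4-methylidene-5-oxooxolan-3-yl}-3-methylpent-3-en-1-yl 2-methylprop-2-enoate | C=C(C)C(=O)O[C@H](C/C(C)=C/CO)[C@H]1C(=C)C(=O)O[C@@H]1/C=C(\C)CI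
F2 | step 5 | 2-(trimethylsilyl)ethyl propiolate | C#CC(=O)OCC[Si](C)(C)C
F3 | step 5 | 2-(trimethylsilyl)ethyl 2-(diisobutylalumino)acrylate | C=C([Al](CC(C)C)CC(C)C)C(=O)OCC[Si](C)(C)C
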